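Retrosynthesis (germacrane numbering): the C8 tiglate and C13 acetate are cut first, then the butenolide at C7=C11 and O6–C12 (back to a C6 ketone and a silyloxypyruvate), then the oxirane (back to a Z C4=C5 enone).
Enabling feature: the oxygen-bearing ring carbons C1 and C6 face each other 1,6 across the ten-membered ring. Joining them as C1=C6 folds the macrocycle into an octalin whose ring A (C1–C6) is a reduced anisole and whose ring B (C1, C10, C9, C8, C7, C6) carries C8 and C10.
Forward order: ring B is closed onto the anisole (C6–C7 bond, diazoketone to 2-tetralone), ring A is dearomatised, ozone deletes the shared C1=C6 bond and unveils the ten-membered ring, then the oxirane and last the butenolide are added.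
Stereochemistry: C10 comes from a Rh/(S)-BINAP conjugate arylation, C8 from a cis-selective hydride reduction of the tetralone, and C1 from a Felkin–Anh reduction next to C10. A temporary 6R carbinol from (S)-CBS reduction steers the peracid to 4R,5S, and after reoxidation the epoxide steers hydride to 6S.

Key step: step 10

Assumption: the tertiary C4 centre made by methyl addition and the C7/C11 centres made by the aldol addition are erased later, so they are carried as epimer mixtures and drawn without configuration. Germacrane numbering is used for all bicyclic and ten-membered compounds.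

Step 1
Reactants: 1 4-methoxyphenylboronic acid; 2 methyl (E)-but-2-enoate (methyl crotonate)
Product: 3 methyl (R)-3-(4-methoxyphenyl)butanoate
Conditions: Rh(acac)(C2H4)2 (3 mol %), (S)-BINAP, 1,4-dioxane/H2O 10:1, 100 °C
Reagents that add atoms: none
Why: Hayashi–Miyaura rhodium-catalysed asymmetric 1,4-addition, in which the aryl–rhodium/(S)-BINAP species binds the α-si face of the E-enoate so that insertion should create C10 as R before hydrolysis releases the ester.

Step 2
Reactants: 3 methyl (R)-3-(4-methoxyphenyl)butanoate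
Product: 4 (R)-3-(4-methoxyphenyl)butanoic acid
Conditions: LiOH, THF/H2O, rt; then aq. HCl
Reagents that add atoms: lithium hydroxide, [Li+].[OH-]
Why: Plain ester saponification, which leaves the β-stereocentre untouched because it carries no acidic hydrogen.

Step 3
Reactants: 4 (R)-3-(4-methoxyphenyl)butanoic acid
Product: 6 (R)-1-diazo-4-(4-methoxyphenyl)pentan-2-one, via acid chloride 5 (not isolated)
Conditions: (COCl)2, DMF (cat.), CH2Cl2, 0 °C → rt; concentrate; CH2N2 (excess), Et2O, 0 °C
Reagents that add atoms: diazomethane, C=[N+]=[N-]; oxalyl chloride, O=C(Cl)C(=O)Cl (chlorine of 5 only)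
Why: Acylation of diazomethane by an acid chloride (first stage of the Arndt–Eistert sequence), with a second equivalent of diazomethane taking up HCl so that no chloromethyl ketone forms.

Step 4
Reactants: 6 (R)-1-diazo-4-(4-methoxyphenyl)pentan-2-one
Product: 8 (4R)-7-methoxy-4-methyl-3,4-dihydronaphthalen-2(1H)-one, via azulenone 7 (not isolated)
Conditions: Rh2(OAc)4 (0.5 mol %), CH2Cl2, reflux, slow addition; then CF3CO2H, CH2Cl2, 0 °C
Reagents that add atoms: none
Why: Intramolecular Buchner reaction (carbenoid cyclopropanation of the ipso–ortho bond and norcaradiene opening) followed by acid-induced rearomatisation of the azulenone, a known entry to 2-tetralones that forms the C6–C7 bond and closes six-membered ring B without touching C10.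

Step 5
Reactants: 8 (4R)-7-methoxy-4-methyl-3,4-dihydronaphthalen-2(1H)-one
Product: 9 (2S,4R)-7-methoxy-4-methyl-1,2,3,4-tetrahydronaphthalen-2-ol (cis)
Conditions: NaBH4, MeOH, −20 °C
Reagents that add atoms: none
Why: Borohydride reduction of a 3-substituted cyclohexanone type ketone, where axial attack on the conformer with a pseudoequatorial methyl group and attack anti to a pseudoaxial methyl group both lead to the C8 alcohol cis to the C10 methyl group (8S).

Step 6
Reactants: 9 (2S,4R)-7-methoxy-4-methyl-1,2,3,4-tetrahydronaphthalen-2-ol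
Product: 10 tert-butyl{[(2S,4R)-7-methoxy-4-methyl-1,2,3,4-tetrahydronaphthalen-2-yl]oxy}dimethylsilane
Conditions: TBSCl, imidazole, DMF, rt
Reagents that add atoms: tert-butyldimethylsilyl chloride, CC(C)(C)[Si](C)(C)Cl
Why: Imidazole-promoted silylation of a secondary alcohol, giving an ether that withstands dissolving metal, organocerium reagent, ozone, hydrides and amide base.

Step 7
Reactants: 10 tert-butyl{[(2S,4R)-7-methoxy-4-methyl-1,2,3,4-tetrahydronaphthalen-2-yl]oxy}dimethylsilane
Product: 12 (5R,7S)-7-(tert-butyldimethylsilyloxy)-5-methyl-3,4,5,6,7,8-hexahydronaphthalen-2(1H)-one, via dienol ether 11 (not isolated)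
Conditions: Li, NH3(l), THF, t-BuOH, −78 → −33 °C; then (CO2H)2, THF/H2O, rt
Reagents that add atoms: water, O
Why: Birch reduction places hydrogen on the unsubstituted C2 and C5 and so leaves the enol ether C3=C4 and the tetrasubstituted C1=C6 alkene, after which oxalic acid hydrolyses the enol ether to the C4 ketone without moving the β,γ double bond into conjugation.

Step 8
Reactants: 12 (5R,7S)-7-(tert-butyldimethylsilyloxy)-5-methyl-3,4,5,6,7,8-hexahydronaphthalen-2(1H)-one
Product: 13 (5R,7S)-7-(tert-butyldimethylsilyloxy)-2,5-dimethyl-1,2,3,4,5,6,7,8-octahydronaphthalen-2-ol (C4 epimers)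
Conditions: CeCl3 (anhydrous), MeLi, THF, −78 °C; aq. NH4Cl
Reagents that add atoms: methyllithium, [Li]C
Why: Organocerium 1,2-addition, chosen because the weakly basic reagent does not enolise the doubly activated C5 methylene, and both C4 epimers are usable since C4 becomes sp2 in step 11.

Step 9
Reactants: 13 (5R,7S)-7-(tert-butyldimethylsilyloxy)-2,5-dimethyl-1,2,3,4,5,6,7,8-octahydronaphthalen-2-ol
Product: 14 (5R,7S)-7-(tert-butyldimethylsilyloxy)-2,5-dimethyl-1,2,3,4,5,6,7,8-octahydronaphthalen-2-yl acetate (C1=C6 octalin with C4 acetate)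
Conditions: Ac2O, Et3N, DMAP, CH2Cl2, rt
Reagents that add atoms: acetic anhydride, CC(=O)OC(C)=O
Why: DMAP-catalysed (Steglich-type) acylation of a tertiary alcohol, which makes the C4 oxygen a far better leaving group than the C8 silyloxy group for the elimination in step 11.

Step 10
Reactants: 14 (5R,7S)-7-(tert-butyldimethylsilyloxy)-2,5-dimethyl-1,2,3,4,5,6,7,8-octahydronaphthalen-2-yl acetate
Product: 17 (8S,10R)-4-acetoxy-8-(tert-butyldimethylsilyloxy)-4,10-dimethylcyclodecane-1,6-dione, via primary ozonide 15 (not isolated), via secondary ozonide 16 (not isolated)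
Conditions: O3/O2, CH2Cl2, −78 °C; N2 purge; Me2S, −78 °C → rt
Reagents that add atoms: ozone, [O-][O+]=O
Why: Ozone adds as a 1,3-dipole to C1=C6 to give 15, cycloreversion to a ketone and a carbonyl oxide held in one chain and their recombination give 16, and dimethyl sulfide reduces 16 to the C1 and C6 ketones (Criegee mechanism). The closest known reaction is the ozonolysis of Δ9,10-octalins obtained by Birch reduction of tetralins, which gives cyclodecane-1,6-diones. No ring is closed by bond formation: the ten-membered ring C1–C10 appears because the bond shared by rings A and B is deleted, so no entropically costly medium-ring closure is needed. No stereocentre is formed, C8 is remote from the reacting atoms, and C10, now α to the C1 ketone, is protected from epimerisation by the neutral reductive work-up. The only selectivity needed is chemoselectivity, and it is secured because 14 holds a single C=C bond and no arene, while the silyl ether and the tertiary acetate are inert to ozone at −78 °C. The acetate ends up β to the C6 ketone, ready for elimination.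

Step 11
Reactants: 17 (8S,10R)-4-acetoxy-8-(tert-butyldimethylsilyloxy)-4,10-dimethylcyclodecane-1,6-dione
Product: 18 (4Z,8S,10R)-8-(tert-butyldimethylsilyloxy)-4,10-dimethylcyclodec-4-ene-1,6-dione
Conditions: DBU (1.1 equiv), CH2Cl2, 0 °C
Reagents that add atoms: none
Why: E1cB elimination of a β-acetoxy ketone, in which only the C5 enolate carries a competent leaving group (acetate against silyloxide at C8), loss of acetate should outrun reversible transannular aldol addition, and the Z enone is expected because a cis double bond is markedly less strained than a trans one in a ten-membered ring.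

Step 12
Reactants: 18 (4Z,8S,10R)-8-(tert-butyldimethylsilyloxy)-4,10-dimethylcyclodec-4-ene-1,6-dione
Product: 19 (1S,4Z,8S,10R)-8-(tert-butyldimethylsilyloxy)-1-hydroxy-4,10-dimethylcyclodec-4-en-6-one
Conditions: NaBH4, CH2Cl2/MeOH 1:1, −78 °C
Reagents that add atoms: none
Why: Chemoselective low-temperature borohydride reduction (a saturated ketone reacts faster than a β,β-disubstituted conjugated enone), with Felkin–Anh attack anti to the C9 branch on C10 expected to give the 1,10-anti alcohol (1S).

Step 13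
Reactants: 19 (1S,4Z,8S,10R)-8-(tert-butyldimethylsilyloxy)-1-hydroxy-4,10-dimethylcyclodec-4-en-6-one
Product: 20 (1S,4Z,8S,10R)-1-acetoxy-8-(tert-butyldimethylsilyloxy)-4,10-dimethylcyclodec-4-en-6-one
Conditions: Ac2O, pyridine, DMAP (cat.), CH2Cl2, 0 °C
Reagents that add atoms: acetic anhydride, CC(=O)OC(C)=O
Why: DMAP-catalysed acetylation, carried out at once so that the C1 hydroxyl cannot add across the ring to C4 of the enone, installs the first acetate of the target.

Step 14
Reactants: 20 (1S,4Z,8S,10R)-1-acetoxy-8-(tert-butyldimethylsilyloxy)-4,10-dimethylcyclodec-4-en-6-one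
Product: 21 (1S,4Z,6R,8S,10R)-1-acetoxy-8-(tert-butyldimethylsilyloxy)-4,10-dimethylcyclodec-4-en-6-ol
Conditions: (S)-1-methyl-3,3-diphenyltetrahydro-3H-pyrrolo[1,2-c][1,3,2]oxazaborole [(S)-Me-CBS, 20 mol %], catecholborane, toluene, −78 °C
Reagents that add atoms: none
Why: Corey–Bakshi–Shibata reduction, in which the alkenyl branch acts as the large group and C7H2 as the small one, so that the (S)-catalyst should give the 6R allylic alcohol by reagent control while catecholborane avoids hydroboration and 1,4-reduction.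

Step 15
Reactants: 21 (1S,4Z,6R,8S,10R)-1-acetoxy-8-(tert-butyldimethylsilyloxy)-4,10-dimethylcyclodec-4-en-6-ol
Product: 22 (1S,4R,5S,6R,8S,10R)-1-acetoxy-8-(tert-butyldimethylsilyloxy)-4,5-epoxy-4,10-dimethylcyclodecan-6-ol
Conditions: mCPBA, CH2Cl2, 0 °C
Reagents that add atoms: 3-chloroperoxybenzoic acid, OOC(=O)c1cccc(Cl)c1
Why: Hydroxyl-directed (Henbest) peracid epoxidation, stereospecific for the Z alkene, in which A(1,3) strain with C3 holds H6 in the alkene plane so that the hydroxyl group lies on the outer face of the ring and guides the peracid there to give the cis epoxide 4R,5S (threo to 6R).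

Step 16
Reactants: 22 (1S,4R,5S,6R,8S,10R)-1-acetoxy-8-(tert-butyldimethylsilyloxy)-4,5-epoxy-4,10-dimethylcyclodecan-6-ol
Product: 23 (1S,4R,5R,8S,10R)-1-acetoxy-8-(tert-butyldimethylsilyloxy)-4,5-epoxy-4,10-dimethylcyclodecan-6-one
Conditions: Dess–Martin periodinane, pyridine, CH2Cl2, 0 °C → rt
Reagents that add atoms: none
Why: Dess–Martin oxidation under buffered conditions removes the auxiliary C6 centre once it has done its work and restores the ketone needed for the C7–C11 bond, the oxirane carbons keeping their geometry (C5 is named R only because the C6 carbonyl now outranks C4).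

Step 17
Reactants: 24 ethyl 2-(hydroxymethyl)acrylate
Product: 25 ethyl 2-[(tert-butyldimethylsilyloxy)methyl]acrylate
Conditions: TBSCl, imidazole, CH2Cl2, 0 °C → rt
Reagents that add atoms: tert-butyldimethylsilyl chloride, CC(C)(C)[Si](C)(C)Cl
Why: Imidazole-promoted silylation of a primary allylic alcohol.

Step 18
Reactants: 25 ethyl 2-[(tert-butyldimethylsilyloxy)methyl]acrylate
Product: 27 ethyl 3-(tert-butyldimethylsilyloxy)-2-oxopropanoate, via acrylate ozonide 26 (not isolated)
Conditions: O3/O2, CH2Cl2, −78 °C; Me2S, −78 °C → rt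
Reagents that add atoms: ozone, [O-][O+]=O
Why: Ozonolysis of a 1,1-disubstituted acrylate with reductive work-up, a standard route to α-keto esters.

Step 19
Reactants: 23 (1S,4R,5R,8S,10R)-1-acetoxy-8-(tert-butyldimethylsilyloxy)-4,5-epoxy-4,10-dimethylcyclodecan-6-one; 27 ethyl 3-(tert-butyldimethylsilyloxy)-2-oxopropanoate
Product: 29 ethyl 2-[(1S,4R,5R,8S,10R)-1-acetoxy-8-(tert-butyldimethylsilyloxy)-4,5-epoxy-4,10-dimethyl-6-oxocyclodecan-7-yl]-3-(tert-butyldimethylsilyloxy)-2-hydroxypropanoate (C7/C11 epimers), via lithium enolate 28 (not isolated)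
Conditions: LiHMDS (1.05 equiv), THF, −78 °C; 27, −78 °C; AcOH, −78 °C
Reagents that add atoms: lithium hexamethyldisilazide, [Li+].C[Si](C)(C)[N-][Si](C)(C)C (lithium of 28 only)
Why: Directed aldol addition of a kinetic lithium enolate to the very electrophilic keto group of an α-keto ester, in which C7 is the only enolisable position of the epoxy ketone, LiHMDS leaves the less acidic acetate alone, and the new C7 and C11 centres need no control because both become sp2 in step 21.

Step 20
Reactants: 29 ethyl 2-[(1S,4R,5R,8S,10R)-1-acetoxy-8-(tert-butyldimethylsilyloxy)-4,5-epoxy-4,10-dimethyl-6-oxocyclodecan-7-yl]-3-(tert-butyldimethylsilyloxy)-2-hydroxypropanoate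
Product: 31 (1S,4R,5S,6S,8S,10R)-1-acetoxy-8,13-bis(tert-butyldimethylsilyloxy)-4,5-epoxy-11-hydroxygermacran-6,12-olide (C7/C11 epimers), via hydroxy ester 30 (not isolated)
Conditions: NaBH4, CeCl3·7H2O, MeOH, −78 → 0 °C
Reagents that add atoms: none
Why: Luche-type reduction of an α,β-epoxy ketone, a reaction type known to favour the anti (erythro) epoxy alcohol, in which hydride enters the cisoid cerium-bridged conformer from the side of the oxirane oxygen, anti to C4 and on the outer face of the ring, to set 6S, and the γ-hydroxy ester then lactonises on warming.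

Step 21
Reactants: 31 (1S,4R,5S,6S,8S,10R)-1-acetoxy-8,13-bis(tert-butyldimethylsilyloxy)-4,5-epoxy-11-hydroxygermacran-6,12-olide
Product: 32 (1S,4R,5S,6S,8S,10R)-1-acetoxy-8,13-bis(tert-butyldimethylsilyloxy)-4,5-epoxygermacr-7(11)-en-6,12-olide
Conditions: Martin sulfurane Ph2S[OC(CF3)2Ph]2, CH2Cl2, 0 °C → rt
Reagents that add atoms: none
Why: Martin sulfurane dehydration of a tertiary alcohol under neutral conditions that spare the epoxide, with loss of H7 rather than a C13 hydrogen expected because it gives the tetrasubstituted endocyclic butenolide and not an enol ether, and with the alkene geometry fixed by the lactone ring.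

Step 22
Reactants: 32 (1S,4R,5S,6S,8S,10R)-1-acetoxy-8,13-bis(tert-butyldimethylsilyloxy)-4,5-epoxygermacr-7(11)-en-6,12-olide
Product: 33 (1S,4R,5S,6S,8S,10R)-1-acetoxy-4,5-epoxy-8,13-dihydroxygermacr-7(11)-en-6,12-olide
Conditions: HF·pyridine, pyridine, THF, 0 °C → rt
Reagents that add atoms: none
Why: Fluoride-driven cleavage of both silyl ethers with a pyridine-buffered HF source, mild enough to leave the acetate, the oxirane and the base-sensitive C6–H of the butenolide alone.

Step 23
Reactants: 33 (1S,4R,5S,6S,8S,10R)-1-acetoxy-4,5-epoxy-8,13-dihydroxygermacr-7(11)-en-6,12-olide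
Product: 34 (1S,4R,5S,6S,8S,10R)-1,13-diacetoxy-4,5-epoxy-8-hydroxygermacr-7(11)-en-6,12-olide
Conditions: AcCl (1 equiv), 2,4,6-collidine, CH2Cl2, −78 °C
Reagents that add atoms: acetyl chloride, CC(=O)Cl
Why: Rate-selective acylation of the primary C13 alcohol in the presence of the hindered secondary C8 alcohol with acetyl chloride and a hindered pyridine base at low temperature.

Step 24
Reactants: 34 (1S,4R,5S,6S,8S,10R)-1,13-diacetoxy-4,5-epoxy-8-hydroxygermacr-7(11)-en-6,12-olide; 35 tiglic acid
Product: 37 (1S,4R,5S,6S,8S,10R)-1,13-diacetoxy-4,5-epoxy-8-tigloyloxygermacr-7(11)-en-6,12-olide (CNP0287840.1), via mixed anhydride 36 (not isolated)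
Conditions: 35, 2,4,6-trichlorobenzoyl chloride, Et3N, toluene, rt; then 34, DMAP, rt
Reagents that add atoms: 2,4,6-trichlorobenzoyl chloride, O=C(Cl)c1c(Cl)cc(Cl)cc1Cl (aroyl group of 36 only)
Why: Yamaguchi esterification through the mixed anhydride, suited to hindered secondary alcohols, with the E geometry of the tiglate retained because it is the stable isomer.

Compound list
1 | 4-methoxyphenylboronic acid | COc1ccc(B(O)O)cc1 | starting material
2 | methyl (E)-but-2-enoate | C/C=C/C(=O)OC | starting material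
3 | methyl (R)-3-(4-methoxyphenyl)butanoate | COC(=O)C[C@@H](C)c1ccc(OC)cc1 | intermediate
4 | (R)-3-(4-methoxyphenyl)butanoic acid | OC(=O)C[C@@H](C)c1ccc(OC)cc1 | intermediate
5 | (R)-3-(4-methoxyphenyl)butanoyl chloride | ClC(=O)C[C@@H](C)c1ccc(OC)cc1 | intermediate
6 | (R)-1-diazo-4-(4-methoxyphenyl)pentan-2-one | [N-]=[N+]=CC(=O)C[C@@H](C)c1ccc(OC)cc1 | intermediate
7 | (3R)-6-methoxy-3-methyl-3,8a-dihydroazulen-1(2H)-one | O=C1C[C@@H](C)C2=CC=C(OC)C=CC12 | intermediate
8 | (4R)-7-methoxy-4-methyl-3,4-dihydronaphthalen-2(1H)-one | O=C1Cc2cc(OC)ccc2[C@H](C)C1 | intermediate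
9 | (2S,4R)-7-methoxy-4-methyl-1,2,3,4-tetrahydronaphthalen-2-ol | O[C@H]1C[C@@H](C)c2ccc(OC)cc2C1 | intermediate
10 | TBS ether of 9 | CC(C)(C)[Si](C)(C)O[C@H]1C[C@@H](C)c2ccc(OC)cc2C1 | intermediate
11 | tert-butyl{[(2S,4R)-7-methoxy-4-methyl-1,2,3,4,5,8-hexahydronaphthalen-2-yl]oxy}dimethylsilane | CC(C)(C)[Si](C)(C)O[C@H]1C[C@@H](C)C2=C(C1)CC(OC)=CC2 | intermediate
12 | (5R,7S)-7-(tert-butyldimethylsilyloxy)-5-methyl-3,4,5,6,7,8-hexahydronaphthalen-2(1H)-one | CC(C)(C)[Si](C)(C)O[C@H]1C[C@@H](C)C2=C(C1)CC(=O)CC2 | intermediate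
13 | (5R,7S)-7-(tert-butyldimethylsilyloxy)-2,5-dimethyl-1,2,3,4,5,6,7,8-octahydronaphthalen-2-ol, C4 epimers | CC(C)(C)[Si](C)(C)O[C@H]1C[C@@H](C)C2=C(C1)CC(C)(O)CC2 | intermediate
14 | acetate of 13 (key-step precursor), C4 epimers | CC(C)(C)[Si](C)(C)O[C@H]1C[C@@H](C)C2=C(C1)CC(C)(OC(C)=O)CC2 | intermediate
15 | primary ozonide (1,2,3-trioxolane on C1–C6) | CC(C)(C)[Si](C)(C)O[C@H]1C[C@@H](C)C23CCC(C)(OC(C)=O)CC2(C1)OOO3 | intermediate
16 | secondary ozonide (C1 and C6 bridged by O and O–O) | CC(C)(C)[Si](C)(C)O[C@H]1C[C@@H](C)C2(CCC(C)(OC(C)=O)CC3(C1)OO2)O3 | intermediate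
17 | (8S,10R)-4-acetoxy-8-(tert-butyldimethylsilyloxy)-4,10-dimethylcyclodecane-1,6-dione, C4 epimers | CC(C)(C)[Si](C)(C)O[C@H]1C[C@@H](C)C(=O)CCC(C)(OC(C)=O)CC(=O)C1 | intermediate
18 | (4Z,8S,10R)-8-(tert-butyldimethylsilyloxy)-4,10-dimethylcyclodec-4-ene-1,6-dione | CC(C)(C)[Si](C)(C)O[C@H]1C[C@@H](C)C(=O)CC/C(C)=C\C(=O)C1 | intermediate
19 | (1S,4Z,8S,10R)-8-(tert-butyldimethylsilyloxy)-1-hydroxy-4,10-dimethylcyclodec-4-en-6-one | CC(C)(C)[Si](C)(C)O[C@H]1C[C@@H](C)[C@@H](O)CC/C(C)=C\C(=O)C1 | intermediate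
20 | (1S,4Z,8S,10R)-1-acetoxy-8-(tert-butyldimethylsilyloxy)-4,10-dimethylcyclodec-4-en-6-one | CC(C)(C)[Si](C)(C)O[C@H]1C[C@@H](C)[C@@H](OC(C)=O)CC/C(C)=C\C(=O)C1 | intermediate
21 | (1S,4Z,6R,8S,10R)-1-acetoxy-8-(tert-butyldimethylsilyloxy)-4,10-dimethylcyclodec-4-en-6-ol | CC(C)(C)[Si](C)(C)O[C@H]1C[C@@H](C)[C@@H](OC(C)=O)CC/C(C)=C\[C@H](O)C1 | intermediate
22 | (1S,4R,5S,6R,8S,10R)-1-acetoxy-8-(tert-butyldimethylsilyloxy)-4,5-epoxy-4,10-dimethylcyclodecan-6-ol | CC(C)(C)[Si](C)(C)O[C@H]1C[C@@H](C)[C@@H](OC(C)=O)CC[C@@]2(C)O[C@H]2[C@H](O)C1 | intermediate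
23 | (1S,4R,5R,8S,10R)-1-acetoxy-8-(tert-butyldimethylsilyloxy)-4,5-epoxy-4,10-dimethylcyclodecan-6-one | CC(C)(C)[Si](C)(C)O[C@H]1C[C@@H](C)[C@@H](OC(C)=O)CC[C@@]2(C)O[C@H]2C(=O)C1 | intermediate
24 | ethyl 2-(hydroxymethyl)acrylate | C=C(CO)C(=O)OCC | starting material
25 | ethyl 2-[(tert-butyldimethylsilyloxy)methyl]acrylate | C=C(CO[Si](C)(C)C(C)(C)C)C(=O)OCC | intermediate
26 | ethyl 3-[(tert-butyldimethylsilyloxy)methyl]-1,2,4-trioxolane-3-carboxylate | CCOC(=O)C1(CO[Si](C)(C)C(C)(C)C)OCOO1 | intermediate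
27 | ethyl 3-(tert-butyldimethylsilyloxy)-2-oxopropanoate | CCOC(=O)C(=O)CO[Si](C)(C)C(C)(C)C | intermediate
28 | lithium C6=C7 enolate of 23 | CC(C)(C)[Si](C)(C)O[C@H]1C[C@@H](C)[C@@H](OC(C)=O)CC[C@@]2(C)O[C@H]2C([O-])=C1.[Li+] | intermediate
29 | aldol adduct, C7–C11 bond, C7/C11 epimers | CC(C)(C)[Si](C)(C)O[C@H]1C[C@@H](C)[C@@H](OC(C)=O)CC[C@@]2(C)O[C@H]2C(=O)C1C(O)(CO[Si](C)(C)C(C)(C)C)C(=O)OCC | intermediate
30 | (6S)-hydroxy ester from 29 | CC(C)(C)[Si](C)(C)O[C@H]1C[C@@H](C)[C@@H](OC(C)=O)CC[C@@]2(C)O[C@H]2[C@@H](O)C1C(O)(CO[Si](C)(C)C(C)(C)C)C(=O)OCC | intermediate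
31 | (1S,4R,5S,6S,8S,10R)-1-acetoxy-8,13-bis(tert-butyldimethylsilyloxy)-4,5-epoxy-11-hydroxygermacran-6,12-olide | CC(C)(C)[Si](C)(C)O[C@H]1C[C@@H](C)[C@@H](OC(C)=O)CC[C@@]2(C)O[C@H]2[C@H]2OC(=O)C(O)(CO[Si](C)(C)C(C)(C)C)C12 | intermediate
32 | (1S,4R,5S,6S,8S,10R)-1-acetoxy-8,13-bis(tert-butyldimethylsilyloxy)-4,5-epoxygermacr-7(11)-en-6,12-olide | CC(C)(C)[Si](C)(C)O[C@H]1C[C@@H](C)[C@@H](OC(C)=O)CC[C@@]2(C)O[C@H]2[C@H]2OC(=O)C(CO[Si](C)(C)C(C)(C)C)=C12 | intermediate
33 | (1S,4R,5S,6S,8S,10R)-1-acetoxy-4,5-epoxy-8,13-dihydroxygermacr-7(11)-en-6,12-olide | O[C@H]1C[C@@H](C)[C@@H](OC(C)=O)CC[C@@]2(C)O[C@H]2[C@H]2OC(=O)C(CO)=C12 | intermediate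
34 | (1S,4R,5S,6S,8S,10R)-1,13-diacetoxy-4,5-epoxy-8-hydroxygermacr-7(11)-en-6,12-olide | O[C@H]1C[C@@H](C)[C@@H](OC(C)=O)CC[C@@]2(C)O[C@H]2[C@H]2OC(=O)C(COC(C)=O)=C12 | intermediate
35 | tiglic acid | C/C=C(\C)C(=O)O | starting material
36 | tiglic 2,4,6-trichlorobenzoic anhydride | C/C=C(\C)C(=O)OC(=O)c1c(Cl)cc(Cl)cc1Cl | intermediate
37 | CNP0287840.1 | C/C=C(\C)C(=O)O[C@H]1C[C@@H](C)[C@@H](OC(C)=O)CC[C@@]2(C)O[C@H]2[C@H]2OC(=O)C(COC(C)=O)=C12 | target

Total step count: 24. Longest linear sequence: 22 steps (steps 1–16 and 19–24 from 1 and 2). Steps 17 and 18 make keto ester 27 in a side branch.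

Steps most likely to fail

Step 11 (elimination to the Z enone). Four processes may interfere:
- kinetic formation of the E isomer;
- drift of the double bond out of conjugation toward C3 or C15 on longer contact with base;
- transannular aldol addition between the two ketones;
- epimerisation at C10.

The fallback sets out from 13 and comes back at 18. The alkene is made while ring A is still intact, so that its cis geometry is imposed by the six-membered ring. Dehydration of 13 with methyl N-(triethylammoniumsulfonyl)carbamate (Burgess reagent) toward the allylic C5 hydrogens gives the ring-A 1,3-diene F1. Titration with one equivalent of ozone, then Me2S, cleaves the more electron-rich tetrasubstituted C1=C6 bond. The surviving C4=C5 bond is deactivated as soon as it is conjugated with the new C6 ketone, which gives 18 without any base.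

Step 19 (aldol addition). Three processes may erode the addition:
- proton transfer from the enolisable keto ester to the enolate;
- retro-aldol cleavage during work-up;
- β-elimination of the C8 silyloxy group from the enolate.

The fallback sets out from 23 and comes back at 34.
- The enolate is added to non-enolisable ethyl glyoxylate to give the glyoxylate aldol F2.
- NaBH4/CeCl3 and lactonisation give the secondary 11-hydroxy lactone F3.
- Dess–Martin oxidation gives the α-keto lactone, which rests as its enol, the 11-hydroxybutenolide F4.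
- Tf2O/2,6-lutidine gives the enol triflate F5.
- Stille coupling with Bu3SnCH2OH (Pd(PPh3)4, LiCl, THF) brings in C13 as the 13-hydroxy butenolide F6.
- Ac2O/pyridine gives the 13-acetate F7, and HF·pyridine frees the C8 hydroxyl to return 34.

This path also avoids the tertiary-alcohol dehydration of step 21.

Step 21 (dehydration). Three things may go wrong:
- loss of a C13 hydrogen instead of H7;
- slow departure of the leaving group next to the lactone carbonyl;
- an outcome that depends on the C7/C11 relative configuration.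

The fallback sets out from 29 and comes back at 32. The elimination is moved to the ketone stage, where only H7 is acidic. Ac2O/DMAP gives the tertiary β-acetoxy ketone F8, and DBU expels acetate by E1cB to give the alkylidene keto ester F9. Luche reduction, now with C7 sp2 and only the oxirane next to the carbonyl, gives the hydroxy ester F10, which lactonises to 32. The price is that the C7=C11 geometry must be controlled or the isomers separated, since only the isomer with the ester cis to C6 can close.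

Further compounds
F1 | step 11 | ring-A 1,3-diene, tert-butyl{[(2S,4R)-4,7-dimethyl-1,2,3,4,5,6-hexahydronaphthalen-2-yl]oxy}dimethylsilane | CC(C)(C)[Si](C)(C)O[C@H]1C[C@@H](C)C2=C(C1)C=C(C)CC2
F2 | step 19 | glyoxylate aldol (C7–CH(OH)CO2Et, C7/C11 epimers) | CC(C)(C)[Si](C)(C)O[C@H]1C[C@@H](C)[C@@H](OC(C)=O)CC[C@@]2(C)O[C@H]2C(=O)C1C(O)C(=O)OCC
F3 | step 19 | secondary 11-hydroxy lactone | CC(C)(C)[Si](C)(C)O[C@H]1C[C@@H](C)[C@@H](OC(C)=O)CC[C@@]2(C)O[C@H]2[C@H]2OC(=O)C(O)C12
F4 | step 19 | 11-hydroxybutenolide | CC(C)(C)[Si](C)(C)O[C@H]1C[C@@H](C)[C@@H](OC(C)=O)CC[C@@]2(C)O[C@H]2[C@H]2OC(=O)C(O)=C12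
F5 | step 19 | enol triflate | CC(C)(C)[Si](C)(C)O[C@H]1C[C@@H](C)[C@@H](OC(C)=O)CC[C@@]2(C)O[C@H]2[C@H]2OC(=O)C(OS(=O)(=O)C(F)(F)F)=C12
F6 | step 19 | 13-hydroxy butenolide (C8 OTBS) | CC(C)(C)[Si](C)(C)O[C@H]1C[C@@H](C)[C@@H](OC(C)=O)CC[C@@]2(C)O[C@H]2[C@H]2OC(=O)C(CO)=C12
F7 | step 19 | 13-acetate (C8 OTBS) | CC(C)(C)[Si](C)(C)O[C@H]1C[C@@H](C)[C@@H](OC(C)=O)CC[C@@]2(C)O[C@H]2[C@H]2OC(=O)C(COC(C)=O)=C12
F8 | step 21 | tertiary β-acetoxy ketone | CC(C)(C)[Si](C)(C)O[C@H]1C[C@@H](C)[C@@H](OC(C)=O)CC[C@@]2(C)O[C@H]2C(=O)C1C(OC(C)=O)(CO[Si](C)(C)C(C)(C)C)C(=O)OCC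
F9 | step 21 | alkylidene keto ester (ester cis to C6) | CC(C)(C)[Si](C)(C)O[C@H]1C[C@@H](C)[C@@H](OC(C)=O)CC[C@@]2(C)O[C@H]2C(=O)/C1=C(/CO[Si](C)(C)C(C)(C)C)C(=O)OCC
F10 | step 21 | hydroxy ester (6S, ester cis to C6) | CC(C)(C)[Si](C)(C)O[C@H]1C[C@@H](C)[C@@H](OC(C)=O)CC[C@@]2(C)O[C@H]2[C@@H](O)/C1=C(/CO[Si](C)(C)C(C)(C)C)C(=O)OCC
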